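The numbers in the tables come from a simulation with made-up constants.

4 questions are put to 5 new flasks, and the doubtful place is the bottom of the ranking, between dusk and autumn.

| setting | violet | grey | ochre | dusk | summer | winter | autumn | midnight |
|---|---|---|---|---|---|---|---|---|
| L | 46 mM | 46 mM | 46 mM | 46 mM | 46 mM | 46 mM | 46 mM | 46 mM |
| D | 46 mM | 46 mM | 46 mM | 46 mM | 46 mM | 46 mM | 46 mM | 46 mM |
| G | 20 mM (fed, over 40 min) | 130 mM (fed, over 40 min) | 55.2 mM (fed, over 40 min) | 40.0 mM (fed, over 150 min) | 150 mM (fed, over 60 min) | 55.2 mM (fed, over 40 min) | 55.2 mM (fed, over 40 min) | 80.0 mM (fed, over 40 min) |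
| Q | 1.1 mM | 1.1 mM | 0.57 mM | 0.60 mM | 1.1 mM | 1.1 mM | 0.40 mM | 0.80 mM |
| remark | run made earlier | run made earlier | run made earlier |  |  |  |  |  |
| time |  |  |  | 10 h | 10 h | 10 h | 10 h | 10 h |

- violet (time / h: E / %): 0.500: 5; 1.00: 13; 1.50: 15; 2.50: 16; 4.00: 18; 8.00: 16
- grey (time / h: E / %): 0.500: 24; 1.00: 40; 1.50: 47; 2.50: 47; 4.00: 44; 8.00: 42
- ochre (time / h: E / %): 1.33: 24; 3.00: 30; 4.00: 30; 6.00: 33; 8.00: 32

(readings scatter by 1.5 percentage points)

- Q is single-handed; L and D are mirror images of each other, charged as a racemate, each of them at the stated concentration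
- steps that have been proposed: 2 G -> J; G <-> Z; G + Q + L -> Q + E; G + Q + D -> Q + X; E <-> X

- ranking by amount of E, in percent of the L and D together charged, from high to low, at 10 h (dusk / summer / winter / autumn / midnight)
- the same order at 1.0 h (dusk / summer / winter / autumn / midnight)
- the amount of E, in percent of the L and D together charged of the flask you put first, at 10 h
- the amount of E, in percent of the L and D together charged of the flask you put last, at 10 h

Dusk charges less G than L, so G is its limiting reagent, and E follows from the capture, the L spent per G charged. Read as E made per G charged, the capture 0.828 is the violet reading, with the scatter of that reading.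

Two extremes can be reckoned for dusk in the head. If each G charged landed on L, E would reach 43.5 %. With the capture of ochre, 0.550 from its reading of 33 %, E would reach 23.9 %.

The step pairing G into J goes with the square of [G] and the step to E with [G] and [Q], so this reckoning places a flask between the extremes by the feed per minute and per Q, with L and D as charged. Dusk has 0.444 min⁻¹, far less than the 2.42 min⁻¹ of ochre and close to the 0.455 min⁻¹ of violet, so the capture of violet is taken for dusk.

E then leaks away, and the fraction left is the easier count. Grey goes from 47 % to 42 % between 2.50 h and 8.00 h. The E of dusk is taken here as standing by the end of its feed, at 2.5 h, and the grey loss carried on from 2.50 h to 10 h leaves 0.858 of it. This reckoning therefore gives dusk 30.9 %.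

Autumn, with a feed per Q of 3.45 min⁻¹, is expected below the ochre reading, which lies above that estimate, so last place stays open here.

The forecast gave summer > midnight > winter > dusk > autumn at 10 h and summer > midnight > winter > autumn > dusk at 1.0 h, with 41 % and 24 %, on the ground that “This fits second-order G loss competing with Q-catalysed reaction, so a slow feed or more Q helps.”

The flask gives summer > midnight > winter > autumn > dusk at 10 h and summer > midnight > winter > autumn > dusk at 1.0 h, with 40.9 % and 28.1 %; dusk stands below the reckoned value.

    2 G → J (k = 0.00162 L mol⁻¹ s⁻¹)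
    G ⇌ Z (K = 0.900, k = 2.58 × 10⁻⁴ s⁻¹)
    G + Q + L → Q + E (k = 10.8 L² mol⁻² s⁻¹)
    G + Q + D → Q + X (k = 0.357 L² mol⁻² s⁻¹)
    E ⇌ X (k = 9.03 × 10⁻⁶ s⁻¹)

In dusk, L keeps 32 % of its charge at 10.0 h, a capture of 0.781, below the violet reading. The half-life of E in dusk by the forward step to X alone, 21 h at 2.34 h, is ten times the 2.0 h half-life of G by the path to E at 10.0 h. The neighbour of dusk with 24 mM of G has a capture of 0.866 and ends with 18.7 % of E.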